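Readings and results were generated by integration from invented constants; scatter was added.

The vessel is closed, stirred and isothermal: solid Z goes into solution and ends partly as D, each D counting as two Z.

| flask | Z | remark | time |
|---|---|---|---|
| north | 0.17 M | run made earlier |  |
| north-west | 0.38 M | run made earlier |  |
| flask | 0.25 M |  | 50 min |

| run | time / min | D / % | Z / % |
|---|---|---|---|
| north | 2.00 | 24 | 0 |
| north | 4.00 | 33 | 4 |
| north | 8.00 | 38 | 0 |
| north | 15.0 | 33 | 0 |
| north | 30.0 | 29 | 1 |
| north-west | 2.00 | 12 | 48 |
| north-west | 4.00 | 28 | 24 |
| north-west | 8.00 | 47 | 0 |
| north-west | 15.0 | 38 | 0 |
| north-west | 30.0 | 44 | 0 |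

(readings scatter by 2 percentage points)

- time, not beyond 50 min, at which the flask holds most D
- the amount of D, in percent of the Z charged, at that time
- earliest time at which at least nineteen twentieths of that best amount are there, in min
- latest time at which they still are, in min

- in percentages every species weighs as the Z in it: one D counts as two
- as a solid, counted per litre of solution: Z
- at the start none of Z is in solution

Turn the amount of Z first. By hand: if the late mixture stands at a balance in which two units make one D, then D follows the square of the rest, and a fuller flask puts a larger share into D. The readings agree: at 30.0 min the north run, charged with 0.17 M, reads 29% D, and the north-west run, charged with 0.38 M, reads 44%. So freeze the balance. Divide the concentration of D by the square of the concentration of all charged Z not in D. North gives 1.69 /M and north-west 1.85 /M, close for readings scattered by 2 percentage points. Carry their mean as the late ratio, an apparent equilibrium constant, 1.77 /M. For the flask, the share of D over the squared remainder equals 2 times that ratio times the charge, 0.885, so my late level is 36.1% D.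

Turn the time next. By hand: D climbs while Z dissolves, then sinks to that level if it has overshot. North reads 38% at 8.00 min and 29% at 30.0 min. Expect the flask's top above 36.1%, and do not ask the ratio for it.

The forecast puts the top at 42% at 9 min, with the window from 6.5 min to 16 min: “The late edge is poorly fixed because the top is flat.”

The flask gives 41.7% at 7.09 min, with the window from 4.81 min to 12.5 min, so the height of the top matches the forecast, while the top comes earlier and the window opens earlier and shuts earlier. At 50.0 min the flask holds 35.8% D, against the 36.1% reckoned.

    2 Q ⇌ D (K = 4.80 /M, k = 0.0148 /M/s)
    Z ⇌ Q, rate k2*(cs2 - [Q]) while solid is left; crystals form when [Q] > cs2 (solubility = 0.210 M, k = 0.0157 /s)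
    Q ⇌ J (K = 0.664, k = 0.00114 /s)

Carry the frozen ratio to the neighbour flask charged with 0.42 M of Z, all else held: it reckons 45.0% D, and at 50.0 min that flask holds 44.7%.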